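**Retrosynthetic overview**

1. Number the benzene ring C1 (CH2CH2OSO3H), C2 and C3 (Br), C4 and C5 (OH), C6 (H). The contiguous Br–Br–OH–OH edge C2–C5 is a hidden 2-acetyl-3,4-dibromofuran: furan C5, C4, C3, C2 become C1, C2, C3, C4, and the acetyl C=O and CH3 become C5 and C6.
2. Last disconnection: the O–SO3H bond, made on the catechol masked as its acetonide (steps 5–7).
3. Key disconnection: the benzene C1–C6 bond, formed by an intramolecular aldol after anodic opening of the furan. The benzene ring is the only ring formed in the route; the furan ring is bought and consumed.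
4. The furan precursor comes from 3,4-dibromofuran by two alpha-lithiations: oxirane for the side chain, then a Weinreb amide for the acetyl group.

Key step: step 4

Assumption: the target is taken as the free hydrogen sulfate as drawn, so the last step ends with proton exchange on a sulfonic acid resin; the acid would be kept cold and dilute or stored as a salt, because concentrated alkyl hydrogen sulfates hydrolyse autocatalytically.

**Route**

Step 1
Reactants: 1 3,4-dibromofuran; 2 oxirane (ethylene oxide)
Product: 3 2-(3,4-dibromofuran-2-yl)ethan-1-ol
Conditions: LiN(i-Pr)2, THF, −78 °C; then oxirane, BF3·OEt2, −78 °C; aq. NH4Cl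
Reagents that add atoms: none
Why: The amide base should remove the alpha proton flanked by the ring oxygen and a bromine (both alpha positions are equivalent) without bromine–lithium exchange, and the BF3-promoted SN2 opening of the epoxide lets the C–C bond form at −78 °C, where the 3-bromo-2-lithiofuran is expected to keep its halogens in place (directed lithiation, then Lewis-acid-assisted epoxide opening).

Step 2
Reactants: 3 2-(3,4-dibromofuran-2-yl)ethan-1-ol
Product: 4 tert-butyl[2-(3,4-dibromofuran-2-yl)ethoxy]dimethylsilane
Conditions: TBSCl, imidazole, DMF, rt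
Reagents that add atoms: tert-butyl(chloro)dimethylsilane (TBSCl), CC(C)(C)[Si](C)(C)Cl
Why: Imidazole-assisted silylation of a primary alcohol masks the hydroxyl for the second lithiation (silyl ether protection).

Step 3
Reactants: 4 tert-butyl[2-(3,4-dibromofuran-2-yl)ethoxy]dimethylsilane; 5 N-methoxy-N-methylacetamide
Product: 6 1-[3,4-dibromo-5-(2-{[tert-butyl(dimethyl)silyl]oxy}ethyl)furan-2-yl]ethan-1-one
Conditions: LiN(i-Pr)2, THF, −78 °C; then 5, −78 to 0 °C; aq. NH4Cl
Reagents that add atoms: none
Why: The only remaining ring proton, again flanked by oxygen and bromine, is removed by the amide base, and the lithiofuran should add once to the amide because the chelated tetrahedral adduct collapses to the ketone only on work-up (Weinreb ketone synthesis).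

Step 4
Reactants: 6 1-[3,4-dibromo-5-(2-{[tert-butyl(dimethyl)silyl]oxy}ethyl)furan-2-yl]ethan-1-one
Product: 11 3,4-dibromo-5-(2-hydroxyethyl)benzene-1,2-diol, via dimethoxydihydrofuran 7 (not isolated), via Z-ene-trione 8 (not isolated), via aldol carbinol 9 (not isolated), via o-quinone 10 (not isolated)
Conditions: (a) undivided cell, graphite anode, Pt cathode, Et4NOTs, MeOH, 0 °C, constant current, ca. 2.5 F/mol; (b) remove MeOH, then 1 M aq. H2SO4–THF (1:1), rt to 40 °C; (c) EtOAc, aq. Na2S2O4, 0 °C
Reagents that add atoms: methanol, CO (its methoxy groups are in 7 only); water, O (its oxygen is in 8 and 9 only)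
Why: Proposed new method: two-electron anodic oxidation of the furan in methanol (radical cation, methanol capture at the alkyl-bearing alpha carbon, second oxidation, methanol capture at the acyl-bearing alpha carbon) should give the 2,5-dimethoxy-2,5-dihydrofuran 7 as a diastereomer mixture of no consequence, and aqueous acid then hydrolyses both ketals and the silyl ether to the (Z)-ene-trione 8, whose cis geometry is inherited from the ring. The methyl group of the 1,2-diketone enolises and adds to the chain ketone in a 6-(enolendo)-exo-trig aldol closure that makes the C1–C6 bond and the six-membered carbocycle (9); beta-elimination of water from 9 gives the o-quinone 10, which dithionite reduces to catechol 11. The closest known reaction type is the conversion of 2-acetylfurans into catechols by electrolytic 2,5-dimethoxylation, hydrogenation and acid-induced intramolecular aldol closure; here the hydrogenation is left out, so that the ring closes at the quinone oxidation level and both vinylic bromines stay. No stereocenter remains in 11, since the ketal centres of 7 and the carbinol centre of 9 are destroyed on the way. The step needs the diketone methyl, not the chain CH2, to act as the enol donor (the latter would close onto the acetyl carbonyl and end in a p-quinone); the higher C–H acidity next to the 1,2-dicarbonyl and the hydration that masks the diketone as an acceptor in aqueous acid should favour the wanted mode. A non-nucleophilic acid and removal of methanol before hydrolysis protect the bromine-bearing enone carbons from addition–elimination, and the reductant is added only after closure so that the ene-dione itself is not reduced.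

Step 5
Reactants: 11 3,4-dibromo-5-(2-hydroxyethyl)benzene-1,2-diol
Product: 12 2-(6,7-dibromo-2,2-dimethyl-1,3-benzodioxol-5-yl)ethan-1-ol
Conditions: 2,2-dimethoxypropane, TsOH (cat.), toluene, reflux, 4 Å sieves (Soxhlet); then AcOH–THF–H2O, rt
Reagents that add atoms: 2,2-dimethoxypropane, COC(C)(C)OC
Why: Acid-catalysed transketalisation closes the five-membered cyclic ketal on the two adjacent phenols, whereas any mixed ketal at the primary alcohol is acyclic and should fall off in the mildly acidic aqueous work-up (isopropylidene protection of a catechol).

Step 6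
Reactants: 12 2-(6,7-dibromo-2,2-dimethyl-1,3-benzodioxol-5-yl)ethan-1-ol
Product: 13 triethylammonium 2-(6,7-dibromo-2,2-dimethyl-1,3-benzodioxol-5-yl)ethyl sulfate
Conditions: SO3·NEt3, DMF, 40 °C
Reagents that add atoms: sulfur trioxide–triethylamine complex, CC[N+](CC)(CC)S(=O)(=O)[O-]
Why: The amine–sulfur trioxide complex transfers SO3 to the only free hydroxyl and should give the sulfate monoester directly as its triethylammonium salt (O-sulfation with an SO3–amine complex).

Step 7
Reactants: 13 triethylammonium 2-(6,7-dibromo-2,2-dimethyl-1,3-benzodioxol-5-yl)ethyl sulfate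
Product: 15 2-(2,3-dibromo-4,5-dihydroxyphenyl)ethyl hydrogen sulfate, via triethylammonium catechol sulfate 14 (not isolated)
Conditions: TFA–H2O (9:1), 0 °C to rt; then H2O, sulfonic acid resin (H+ form), 0 °C; freeze-dry
Reagents that add atoms: none
Why: Aqueous trifluoroacetic acid hydrolyses the aryl ketal while a primary alkyl sulfate monoester, which solvolyses only slowly in aqueous acid near room temperature, should persist, and the strongly acidic resin then exchanges the ammonium ion for a proton (acid ketal hydrolysis followed by cation exchange).

**Compound list**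

1 | 3,4-dibromofuran | Brc1cocc1Br | starting material
2 | oxirane (ethylene oxide) | C1CO1 | starting material
3 | 2-(3,4-dibromofuran-2-yl)ethan-1-ol | OCCc1occ(Br)c1Br | intermediate
4 | tert-butyl[2-(3,4-dibromofuran-2-yl)ethoxy]dimethylsilane | CC(C)(C)[Si](C)(C)OCCc1occ(Br)c1Br | intermediate
5 | N-methoxy-N-methylacetamide | CC(=O)N(C)OC | starting material
6 | 1-[3,4-dibromo-5-(2-{[tert-butyl(dimethyl)silyl]oxy}ethyl)furan-2-yl]ethan-1-one | CC(=O)c1oc(CCO[Si](C)(C)C(C)(C)C)c(Br)c1Br | intermediate
7 | 1-[3,4-dibromo-5-(2-{[tert-butyl(dimethyl)silyl]oxy}ethyl)-2,5-dimethoxy-2,5-dihydrofuran-2-yl]ethan-1-one (cis/trans mixture, each racemic) | CC(=O)C1(OC)OC(OC)(CCO[Si](C)(C)C(C)(C)C)C(Br)=C1Br | intermediate (not isolated)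
8 | (4Z)-4,5-dibromo-8-hydroxyoct-4-ene-2,3,6-trione | CC(=O)C(=O)/C(Br)=C(Br)\C(=O)CCO | intermediate (not isolated)
9 | 3,4-dibromo-5-hydroxy-5-(2-hydroxyethyl)cyclohex-3-ene-1,2-dione (racemic) | OCCC1(O)CC(=O)C(=O)C(Br)=C1Br | intermediate (not isolated)
10 | 3,4-dibromo-5-(2-hydroxyethyl)cyclohexa-3,5-diene-1,2-dione | OCCC1=CC(=O)C(=O)C(Br)=C1Br | intermediate (not isolated)
11 | 3,4-dibromo-5-(2-hydroxyethyl)benzene-1,2-diol | OCCc1cc(O)c(O)c(Br)c1Br | intermediate
12 | 2-(6,7-dibromo-2,2-dimethyl-1,3-benzodioxol-5-yl)ethan-1-ol | CC1(C)Oc2cc(CCO)c(Br)c(Br)c2O1 | intermediate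
13 | triethylammonium 2-(6,7-dibromo-2,2-dimethyl-1,3-benzodioxol-5-yl)ethyl sulfate | CC1(C)Oc2cc(CCOS(=O)(=O)[O-])c(Br)c(Br)c2O1.CC[NH+](CC)CC | intermediate
14 | triethylammonium 2-(2,3-dibromo-4,5-dihydroxyphenyl)ethyl sulfate | [O-]S(=O)(=O)OCCc1cc(O)c(O)c(Br)c1Br.CC[NH+](CC)CC | intermediate (not isolated)
15 | 2-(2,3-dibromo-4,5-dihydroxyphenyl)ethyl hydrogen sulfate | O=S(=O)(O)OCCc1cc(O)c(O)c(Br)c1Br | target

**Step count**

Total steps: 7. Longest linear sequence: 7 steps (1 to 15).

**Steps most likely to fail**

Step 4 (Proposed new method). Several processes can go wrong: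
- The electron-poor furan may be oxidised inefficiently at the anode.
- The chain methylene may enolise in place of the diketone methyl and close onto the acetyl carbonyl.
- The free hydroxyl or the solvent may displace a vinylic bromide by addition–elimination.
- The o-quinone may decay before it is reduced.

The fallback sets out from 6 and returns at 11, using only known chemistry. The electrolysis alone, the established anodic dimethoxylation of 2-acylfurans, is run and 7 is isolated. Hydrogenation (H2, Raney Ni, Et3N, MeOH, rt) saturates the ring double bond and removes both bromines, giving 1-[5-(2-{[tert-butyl(dimethyl)silyl]oxy}ethyl)-2,5-dimethoxyoxolan-2-yl]ethan-1-one F1. Hot dilute aqueous H2SO4 then hydrolyses the ketals and the silyl ether and closes the saturated 1,2,5-triketone to 4-(2-hydroxyethyl)benzene-1,2-diol F2, which is the established furan-to-catechol sequence. Two equivalents of Br2 in AcOH at 10 °C should then brominate para to one hydroxyl and ortho to the other, the position between the side chain and a hydroxyl being the most hindered, and so give 11.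

Step 7. The sulfate ester may be lost by acid solvolysis while the ketal on the electron-poor benzodioxole is cleaved, or the ketal may cleave only partly. The fallback sets out from 11 and returns at 14, replacing the acid-labile mask by a base-labile one. Phenolate-selective acetylation (Ac2O, aq. NaHCO3–THF, 0 °C) gives 3,4-dibromo-5-(2-hydroxyethyl)-1,2-phenylene diacetate F3. Sulfation with SO3·NEt3 in DMF gives triethylammonium 2-(4,5-diacetoxy-2,3-dibromophenyl)ethyl sulfate F4. Ammonolysis (NH3, MeOH, 0 °C, degassed) removes both acetates under conditions that leave the sulfate alone and gives 14, which the resin treatment of step 7 turns into 15.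

Step 1. The epoxide may open too slowly, so that the lithiofuran migrates its halogens or fragments as it warms, or BF3 may oligomerise the epoxide. The fallback sets out from 1 and returns at 3, building the two-carbon chain one carbon at a time. Lithiation as before and a DMF quench, which is fast at −78 °C, give 3,4-dibromofuran-2-carbaldehyde F5. Wittig methylenation (Ph3PCH3Br, KOt-Bu, THF, 0 °C) gives 3,4-dibromo-2-ethenylfuran F6. Anti-Markovnikov hydroboration with 9-BBN and oxidation (NaOH, H2O2) then give 3.

**Further compounds**

F1 | step 4 | 1-[5-(2-{[tert-butyl(dimethyl)silyl]oxy}ethyl)-2,5-dimethoxyoxolan-2-yl]ethan-1-one | CC(=O)C1(OC)CCC(OC)(CCO[Si](C)(C)C(C)(C)C)O1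
F2 | step 4 | 4-(2-hydroxyethyl)benzene-1,2-diol | OCCc1ccc(O)c(O)c1
F3 | step 7 | 3,4-dibromo-5-(2-hydroxyethyl)-1,2-phenylene diacetate | CC(=O)Oc1cc(CCO)c(Br)c(Br)c1OC(C)=O
F4 | step 7 | triethylammonium 2-(4,5-diacetoxy-2,3-dibromophenyl)ethyl sulfate | CC(=O)Oc1cc(CCOS(=O)(=O)[O-])c(Br)c(Br)c1OC(C)=O.CC[NH+](CC)CC
F5 | step 1 | 3,4-dibromofuran-2-carbaldehyde | O=Cc1occ(Br)c1Br
F6 | step 1 | 3,4-dibromo-2-ethenylfuran | C=Cc1occ(Br)c1Br
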